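**Retrosynthetic overview**
- The C4 acetate comes from a C4 ketone (hydride delivered trans to the 2-phenyl group); C2 comes from enantioselective 1,4-reduction of a 2-phenyl-4-pyranone; the pyran ring comes from an ynone by oxygen addition at C2 and addition–elimination at C8a with loss of methanol.
- The strategy rests on C4: it is the only oxygenated carbon lying between ring A carbon C4a and the C3–C2(Ph) unit, so it is brought in as carbon monoxide between a C4a iodide and phenylacetylene (C4a–C4 and C4–C3 made together).
- The ring A 2-iodo-3-methoxy enone comes from a cyclohexane-1,3-dione, made by Claisen cyclisation of a keto ester derived from (R)-pantolactone (C5, C6, C7 from the lactone; C8 set by chelation-controlled methyl addition).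
- Order of ring formation: ring A (step 8), then the pyran ring (step 12).

Key step: step 11

Remark: atom labels C2–C8a follow the chromene numbering of the target throughout.
Assumption: the (R) antipode of DTBM-SEGPHOS is taken as the one that delivers hydride to the C2 face opposite the acetonide (giving 2R); if a test run shows the reverse sense, the (S) ligand takes its place.

**Step 1**
Reactants: 1 (R)-pantolactone; 2 ethyl vinyl ether
Product: 4 (3R)-2-(1-ethoxyethenyl)-4,4-dimethyloxolane-2,3-diol (lactol; anomer mixture), via 1-ethoxyvinyllithium 3 (not isolated)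
Conditions: 2 (excess), t-BuLi (2.5 equiv), THF, −78 → 0 °C; then 1, THF, −78 °C; aq. NH4Cl
Reagents that add atoms: none
Why: Addition of an acyl-anion equivalent (α-lithiated enol ether) to a γ-lactone should stop at the lithium hemiketal at −78 °C, one equivalent being spent on the free hydroxyl, so a single addition at the carbonyl that becomes C8 is expected and the C7 stereocentre of the chiral pool is untouched.

**Step 2**
Reactants: 4 lactol
Product: 5 (3R,4R)-5-ethoxy-2,2,4-trimethylhex-5-ene-1,3,4-triol
Conditions: MeMgBr (4.5 equiv), CH2Cl2–Et2O, −78 → 0 °C; aq. NH4Cl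
Reagents that add atoms: methylmagnesium bromide C[Mg]Br
Why: Grignard addition to the ring-opened α-alkoxido ketone under chelation control: the C7 magnesium alkoxide and the C8 carbonyl form a five-membered chelate and methyl should add from the face of the C7 hydrogen, away from the quaternary C6, which sets C8 as R with the two oxygens syn.

**Step 3**
Reactants: 5 triol
Product: 6 (3R,4R)-6-(tert-butyldimethylsilyloxy)-2-ethoxy-3,5,5-trimethylhex-1-ene-3,4-diol
Conditions: TBSCl (1.1 equiv), Et3N, DMAP (cat.), CH2Cl2, 0 °C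
Reagents that add atoms: tert-butyldimethylsilyl chloride CC(C)(C)[Si](C)(C)Cl
Why: Selective silylation of the primary hydroxyl (the secondary one lies between two quaternary carbons and the third is tertiary) under basic conditions that spare the enol ether, so that only the C7/C8 diol is left for the acetonide.

**Step 4**
Reactants: 6 silyl ether
Product: 8 1-[(4R,5R)-5-[1-(tert-butyldimethylsilyloxy)-2-methylpropan-2-yl]-2,2,4-trimethyl-1,3-dioxolan-4-yl]ethan-1-one, via keto diol 7 (not isolated)
Conditions: PPTS (cat.), acetone–H2O (50:1), rt; then 2,2-dimethoxypropane (excess), CSA (cat.), rt; Et3N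
Reagents that add atoms: water O; 2,2-dimethoxypropane COC(C)(C)OC
Why: Acid-catalysed hydrolysis of the 1-alkoxyvinyl ether unmasks the C8a methyl ketone and acid-catalysed transketalisation then closes the only free diol (C7/C8) to the dioxolane, both being standard operations that a primary silyl ether survives.

**Step 5**
Reactants: 8 silyl ether
Product: 9 1-[(4R,5R)-5-(1-hydroxy-2-methylpropan-2-yl)-2,2,4-trimethyl-1,3-dioxolan-4-yl]ethan-1-one (in equilibrium with its cyclic hemiketal)
Conditions: Bu4NF, THF, 0 °C → rt; aq. NH4Cl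
Reagents that add atoms: none
Why: Fluoride-induced desilylation of a primary silyl ether, to which the acetonide and the non-epimerisable α-quaternary ketone are inert.

**Step 6**
Reactants: 9 alcohol
Product: 10 2-[(4R,5R)-5-acetyl-2,2,5-trimethyl-1,3-dioxolan-4-yl]-2-methylpropanoic acid
Conditions: TEMPO (20 mol %), PhI(OAc)2 (2.5 equiv), MeCN–H2O (1:1), rt
Reagents that add atoms: water O
Why: Oxoammonium-mediated oxidation of a primary alcohol through the aldehyde hydrate to the carboxylic acid in aqueous acetonitrile, which drains the open hydroxy ketone from its hemiketal and leaves the acetonide intact at near-neutral pH.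

**Step 7**
Reactants: 10 acid
Product: 11 methyl 2-[(4R,5R)-5-acetyl-2,2,5-trimethyl-1,3-dioxolan-4-yl]-2-methylpropanoate
Conditions: MeI, K2CO3, DMF, rt
Reagents that add atoms: iodomethane CI
Why: O-Alkylation of the carboxylate with iodomethane, the carbonate being too weak a base to enolise the methyl ketone.

**Step 8**
Reactants: 11 keto ester
Product: 12 (3aR,7aR)-2,2,3a,7,7-pentamethyltetrahydro-1,3-benzodioxole-4,6-dione (ring A 1,3-dione with C7/C8 acetonide)
Conditions: KOt-Bu (2.5 equiv), THF, 0 °C → rt; cold 1 M HCl to pH 3–4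
Reagents that add atoms: none
Why: Intramolecular Claisen (Dieckmann-type) condensation: the ketone can enolise only toward C4a, the ester has no α-hydrogen, the two chains are cis on the dioxolane, and deprotonation of the 1,3-dione drives the 6-exo-trig closure of ring A, the same closure that gives 4,4-dimethylcyclohexane-1,3-dione from a 2,2-dimethyl-5-oxohexanoate.

**Step 9**
Reactants: 12 dione
Product: 13 (3aR,7aR)-4-methoxy-2,2,3a,7,7-pentamethyl-7,7a-dihydro-1,3-benzodioxol-6(3aH)-one (methyl enol ether at C8a)
Conditions: MeOH–2,2-dimethoxypropane (2:1), CSA (5 mol %), 0 °C → rt, stopped at full conversion with Et3N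
Reagents that add atoms: methanol CO
Why: Acid-catalysed enol etherification of a cyclic 1,3-dione in which methanol should add to the C8a carbonyl, the more electrophilic one because of the adjacent axial C8–O bond, and not to C5 beside the gem-dimethyl carbon, while the dimethoxypropane keeps the medium dry so that the kinetic C8a ether does not equilibrate and the acetonide is not methanolysed.

**Step 10**
Reactants: 13 methyl enol ether
Product: 14 (3aR,7aR)-5-iodo-4-methoxy-2,2,3a,7,7-pentamethyl-7,7a-dihydro-1,3-benzodioxol-6(3aH)-one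
Conditions: NIS (1.2 equiv), MeCN, 0 °C → rt, dark
Reagents that add atoms: N-iodosuccinimide O=C1CCC(=O)N1I
Why: Electrophilic α-iodination of a vinylogous ester, whose C4a is the only nucleophilic carbon and carries the only vinylic hydrogen.

**Step 11**
Reactants: 14 ring A 2-iodo-3-methoxy enone; 15 carbon monoxide; 16 phenylacetylene
Product: 17 (3aR,7aR)-4-methoxy-2,2,3a,7,7-pentamethyl-5-(3-phenylprop-2-ynoyl)-7,7a-dihydro-1,3-benzodioxol-6(3aH)-one
Conditions: PdCl2(PPh3)2 (5 mol %), CuI (2 mol %), Et3N (3 equiv), THF, CO (10 bar), 40 °C; 16 (1.5 equiv) added over 6 h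
Reagents that add atoms: none
Why: Zerovalent palladium, formed in situ from the divalent precatalyst, should add oxidatively to C4a–I; migratory insertion of CO then makes C4a–C4, and transfer of the phenylethynyl group from copper followed by reductive elimination makes C4–C3. The closest known reaction is the carbonylative Sonogashira coupling of aryl and alkenyl iodides with terminal alkynes to alkynones, as used in the first stage of carbonylative flavone annulations. No ring is closed and no stereocentre is formed; C7 and C8 carry no acidic hydrogen and cannot epimerise. The selectivity needed is CO insertion ahead of direct alkynylation: the alkenylpalladium sits between C5=O and C8a–OMe, which slows transmetalation at that crowded carbon, and CO pressure with slow alkyne addition keeps the acetylide concentration low. The second need is that C8a and the acylpalladium are not attacked by other nucleophiles, which the anhydrous medium, the tertiary amine base and the acetonide on the C7/C8 hydroxyls secure.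

**Step 12**
Reactants: 17 ynone
Product: 19 (7R,8R)-6,6,8-trimethyl-2-phenyl-7,8-(propane-2,2-diyldioxy)-7,8-dihydro-4H-chromene-4,5(6H)-dione, via enol acetate 18 (not isolated)
Conditions: AcOH (3 equiv), PBu3 (20 mol %), toluene, rt → 50 °C; then K2CO3 (20 mol %), MeOH, 0 °C → rt
Reagents that add atoms: acetic acid CC(=O)O
Why: Phosphine-catalysed conjugate addition of acetic acid puts an oxygen on C2 as an enol acetate, methanolysis frees the 1,3-diketone enolate, and its C2 oxygen closes the pyranone by 6-endo-trig addition–elimination at C8a with loss of methoxide; since no water or hydroxide is present and methoxide attack at C8a is degenerate, the C8a marker cannot be lost through the free triketone.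

**Step 13**
Reactants: 19 pyranone
Product: 20 (2R,7R,8R)-6,6,8-trimethyl-2-phenyl-7,8-(propane-2,2-diyldioxy)-2,3,7,8-tetrahydro-4H-chromene-4,5(6H)-dione
Conditions: Cu(OAc)2·H2O (5 mol %), (R)-DTBM-SEGPHOS (5.5 mol %), (EtO)2MeSiH (3 equiv), t-BuOH (2 equiv), toluene, 0 °C; aq. NH4Cl
Reagents that add atoms: none
Why: Copper hydride asymmetric conjugate reduction (chiral bisphosphine and silane, as applied to β,β-disubstituted enones, coumarins and chromones) should deliver hydride to C2 of the trisubstituted C2=C3 bond under ligand control on the face opposite the acetonide, setting C2 as R; the tetrasubstituted C4a=C8a bond is too hindered for this catalyst, and tert-butanol protonates the copper enolate before it can expel the ring oxygen.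

**Step 14**
Reactants: 20 dihydropyranone
Product: 21 (2R,4R,7R,8R)-4-hydroxy-6,6,8-trimethyl-2-phenyl-7,8-(propane-2,2-diyldioxy)-2,3,4,6,7,8-hexahydro-5H-chromen-5-one
Conditions: NaBH4, CeCl3·7H2O, MeOH–THF, −78 °C; acetone, then aq. NH4Cl
Reagents that add atoms: none
Why: Luche 1,2-reduction, in which C4 is the accessible carbonyl (C5 is neopentyl) and hydride should add axially, anti to the pseudo-equatorial 2-phenyl group as in flavanone reductions, giving the 2,4-cis alcohol (4R) without conjugate attack at C8a or base-induced opening of the pyran ring.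

**Step 15**
Reactants: 21 alcohol
Product: 22 (2R,4R,7R,8R)-6,6,8-trimethyl-5-oxo-2-phenyl-7,8-(propane-2,2-diyldioxy)-3,4,5,6,7,8-hexahydro-2H-chromen-4-yl acetate
Conditions: Ac2O, pyridine, DMAP (cat.), CH2Cl2, 0 °C
Reagents that add atoms: acetic anhydride CC(=O)OC(C)=O
Why: Nucleophile-catalysed acylation of the only free hydroxyl under basic conditions that avoid ionisation at the allylic C4.

**Step 16**
Reactants: 22 acetate
Product: 23 (2R,4R,7R,8R)-7,8-dihydroxy-6,6,8-trimethyl-5-oxo-2-phenyl-3,4,5,6,7,8-hexahydro-2H-chromen-4-yl acetate (target)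
Conditions: AcOH–H2O (4:1), 45 °C
Reagents that add atoms: none
Why: Acid-catalysed acetonide hydrolysis in aqueous acetic acid, a medium in which ionisation of the allylic C4 acetate is returned by acetate and in which the vinylogous ester (C5=O) damps the donor power of O1, so the ester and the C4 configuration should survive.

**Compound list**
1 | (R)-pantolactone, (3R)-3-hydroxy-4,4-dimethyloxolan-2-one | CC1(C)COC(=O)[C@@H]1O | starting material
2 | ethyl vinyl ether | C=COCC | starting material
3 | 1-ethoxyvinyllithium | [Li]C(=C)OCC | intermediate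
4 | (3R)-2-(1-ethoxyethenyl)-4,4-dimethyloxolane-2,3-diol (anomer mixture) | CC1(C)COC(O)(C(=C)OCC)[C@@H]1O | intermediate
5 | (3R,4R)-5-ethoxy-2,2,4-trimethylhex-5-ene-1,3,4-triol | OCC(C)(C)[C@@H](O)[C@@](C)(O)C(=C)OCC | intermediate
6 | (3R,4R)-6-(tert-butyldimethylsilyloxy)-2-ethoxy-3,5,5-trimethylhex-1-ene-3,4-diol | CC(C)(C)[Si](C)(C)OCC(C)(C)[C@@H](O)[C@@](C)(O)C(=C)OCC | intermediate
7 | (3R,4R)-6-(tert-butyldimethylsilyloxy)-3,4-dihydroxy-3,5,5-trimethylhexan-2-one | CC(C)(C)[Si](C)(C)OCC(C)(C)[C@@H](O)[C@@](C)(O)C(C)=O | intermediate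
8 | 1-[(4R,5R)-5-[1-(tert-butyldimethylsilyloxy)-2-methylpropan-2-yl]-2,2,4-trimethyl-1,3-dioxolan-4-yl]ethan-1-one | CC(=O)[C@]1(C)OC(C)(C)O[C@@H]1C(C)(C)CO[Si](C)(C)C(C)(C)C | intermediate
9 | 1-[(4R,5R)-5-(1-hydroxy-2-methylpropan-2-yl)-2,2,4-trimethyl-1,3-dioxolan-4-yl]ethan-1-one | CC(=O)[C@]1(C)OC(C)(C)O[C@@H]1C(C)(C)CO | intermediate
10 | 2-[(4R,5R)-5-acetyl-2,2,5-trimethyl-1,3-dioxolan-4-yl]-2-methylpropanoic acid | CC(=O)[C@]1(C)OC(C)(C)O[C@@H]1C(C)(C)C(=O)O | intermediate
11 | methyl 2-[(4R,5R)-5-acetyl-2,2,5-trimethyl-1,3-dioxolan-4-yl]-2-methylpropanoate | CC(=O)[C@]1(C)OC(C)(C)O[C@@H]1C(C)(C)C(=O)OC | intermediate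
12 | (3aR,7aR)-2,2,3a,7,7-pentamethyltetrahydro-1,3-benzodioxole-4,6-dione | O=C1CC(=O)[C@]2(C)OC(C)(C)O[C@@H]2C1(C)C | intermediate
13 | (3aR,7aR)-4-methoxy-2,2,3a,7,7-pentamethyl-7,7a-dihydro-1,3-benzodioxol-6(3aH)-one | O=C1C=C(OC)[C@]2(C)OC(C)(C)O[C@@H]2C1(C)C | intermediate
14 | (3aR,7aR)-5-iodo-4-methoxy-2,2,3a,7,7-pentamethyl-7,7a-dihydro-1,3-benzodioxol-6(3aH)-one | IC1=C(OC)[C@]2(C)OC(C)(C)O[C@@H]2C(C)(C)C1=O | intermediate
15 | carbon monoxide | [C-]#[O+] | starting material
16 | phenylacetylene | C#Cc1ccccc1 | starting material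
17 | (3aR,7aR)-4-methoxy-2,2,3a,7,7-pentamethyl-5-(3-phenylprop-2-ynoyl)-7,7a-dihydro-1,3-benzodioxol-6(3aH)-one | O=C(C#Cc1ccccc1)C1=C(OC)[C@]2(C)OC(C)(C)O[C@@H]2C(C)(C)C1=O | intermediate
18 | 3-[(3aR,7aR)-4-methoxy-2,2,3a,7,7-pentamethyl-6-oxo-3a,6,7,7a-tetrahydro-1,3-benzodioxol-5-yl]-3-oxo-1-phenylprop-1-en-1-yl acetate (E/Z mixture) | CC(=O)OC(=CC(=O)C1=C(OC)[C@]2(C)OC(C)(C)O[C@@H]2C(C)(C)C1=O)c1ccccc1 | intermediate
19 | (7R,8R)-6,6,8-trimethyl-2-phenyl-7,8-(propane-2,2-diyldioxy)-7,8-dihydro-4H-chromene-4,5(6H)-dione | O=C1C=C(c2ccccc2)OC2=C1C(=O)C(C)(C)[C@H]3OC(C)(C)O[C@@]23C | intermediate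
20 | (2R,7R,8R)-6,6,8-trimethyl-2-phenyl-7,8-(propane-2,2-diyldioxy)-2,3,7,8-tetrahydro-4H-chromene-4,5(6H)-dione | O=C1C[C@H](c2ccccc2)OC2=C1C(=O)C(C)(C)[C@H]3OC(C)(C)O[C@@]23C | intermediate
21 | (2R,4R,7R,8R)-4-hydroxy-6,6,8-trimethyl-2-phenyl-7,8-(propane-2,2-diyldioxy)-2,3,4,6,7,8-hexahydro-5H-chromen-5-one | O[C@@H]1C[C@H](c2ccccc2)OC2=C1C(=O)C(C)(C)[C@H]3OC(C)(C)O[C@@]23C | intermediate
22 | (2R,4R,7R,8R)-6,6,8-trimethyl-5-oxo-2-phenyl-7,8-(propane-2,2-diyldioxy)-3,4,5,6,7,8-hexahydro-2H-chromen-4-yl acetate | CC(=O)O[C@@H]1C[C@H](c2ccccc2)OC2=C1C(=O)C(C)(C)[C@H]3OC(C)(C)O[C@@]23C | intermediate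
23 | (2R,4R,7R,8R)-7,8-dihydroxy-6,6,8-trimethyl-5-oxo-2-phenyl-3,4,5,6,7,8-hexahydro-2H-chromen-4-yl acetate | CC(=O)O[C@@H]1C[C@H](c2ccccc2)OC2=C1C(=O)C(C)(C)[C@@H](O)[C@@]2(C)O | target

**Step count**
Total steps: 16. Longest linear sequence: 16 (from (R)-pantolactone; ethyl vinyl ether, carbon monoxide and phenylacetylene each enter in one step).

**Steps most likely to fail**

Step 11 (key step). What may go wrong: direct alkynylation at C4a outrunning CO insertion, or sluggish oxidative addition at the tetrasubstituted iodide with alkyne homocoupling taking over. Fallback, setting out from 14 and returning at 17: iodine–magnesium exchange on 14 with i-PrMgCl·LiCl (THF, −40 °C); addition of the alkenylmagnesium species to 3-phenylprop-2-ynal to give the propargylic alcohol (3aR,7aR)-5-(1-hydroxy-3-phenylprop-2-yn-1-yl)-4-methoxy-2,2,3a,7,7-pentamethyl-7,7a-dihydro-1,3-benzodioxol-6(3aH)-one F2; oxidation of F2 with MnO2 (CH2Cl2) to 17. C4 then comes from the aldehyde carbon and no gas is used.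

Step 9. What may go wrong: methanol adding at C5 instead of C8a, or acid-mediated equilibration of the two enol ethers, so that the marker for O1 ends on the wrong carbon. The regiochemistry is to be checked by HMBC before iodination. Fallback, setting out from 12 and returning at 13: methylation of 12 without selectivity (Me3SiCHN2, MeOH–toluene); chromatographic separation of 13 from its regioisomer (3aR,7aR)-6-methoxy-2,2,3a,7,7-pentamethyl-7,7a-dihydro-1,3-benzodioxol-4(3aH)-one F1; hydrolysis of F1 back to 12 (NaOH, aqueous THF, then acidification) for another pass.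

Step 13. What may go wrong: poor facial selectivity at C2, hydride delivery to C8a, or β-elimination of the copper enolate that opens the pyran ring and scrambles C2 and the O1 position. Fallback, setting out from 19 and returning at 20: hydrogenation of C2=C3 over Pd/C (H2, 1 bar, EtOAc, stopped after one equivalent), which involves no enolate and relies on the acetonide shielding one face; chromatographic separation of 20 from its C2 epimer (2S,7R,8R)-6,6,8-trimethyl-2-phenyl-7,8-(propane-2,2-diyldioxy)-2,3,7,8-tetrahydro-4H-chromene-4,5(6H)-dione F3; return of F3 to 19 by dehydrogenation with DDQ (dioxane, 80 °C).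

**Further compounds**
F1 | step 9 | (3aR,7aR)-6-methoxy-2,2,3a,7,7-pentamethyl-7,7a-dihydro-1,3-benzodioxol-4(3aH)-one | COC1=CC(=O)[C@]2(C)OC(C)(C)O[C@@H]2C1(C)C
F2 | step 11 | (3aR,7aR)-5-(1-hydroxy-3-phenylprop-2-yn-1-yl)-4-methoxy-2,2,3a,7,7-pentamethyl-7,7a-dihydro-1,3-benzodioxol-6(3aH)-one (carbinol epimers) | OC(C#Cc1ccccc1)C1=C(OC)[C@]2(C)OC(C)(C)O[C@@H]2C(C)(C)C1=O
F3 | step 13 | (2S,7R,8R)-6,6,8-trimethyl-2-phenyl-7,8-(propane-2,2-diyldioxy)-2,3,7,8-tetrahydro-4H-chromene-4,5(6H)-dione | O=C1C[C@@H](c2ccccc2)OC2=C1C(=O)C(C)(C)[C@H]3OC(C)(C)O[C@@]23C
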